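**Plan**
- Retrosynthesis first opens the pyran (O1–C2 and C4–C4a), giving a 2,4-dihydroxy-5-methoxyphenyl benzil and 3-methylbut-2-enal. It then cuts both bonds of the carbonyl carbon Cα (C6–Cα and Cα–Cβ).
- Feature used (numbering O1, C2, C3, C4, C4a, C5–C8, C8a; Cα on C6, Cβ on the anisyl ring): Cα is a single carbonyl carbon lying between the oxygenated arene carbon C6 and the anisoyl carbon Cβ. It can therefore be the divalent carbon of an isocyanide, which takes up one nucleophile and one electrophile at the same atom.
- Forward: isovanillin → 4-methoxyresorcinol → bis(methoxymethyl) ether → bromide 5; 4-methoxybenzoyl chloride → Weinreb amide 7; then 5, isocyanide 8 and 7 are joined in one flask to the protected benzil 13 (chain assembly, no ring closes).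
- Both acetals are then removed and the pyran, the only ring made, is closed last with 3-methylbut-2-enal at C4a, the only open position ortho to the free C8a oxygen.
- Stereochemistry: the target has no stereocentre and no stereogenic double bond, so nothing has to be set.

Key step: step 5

Remark on the chemistry: 2-hydroxybenzils such as 14 and 17 are assumed to exist as the open, hydrogen-bonded 1,2-diones (as the natural product does) and not as cyclic hemiketals.

**Step 1**
Reactants: 1 isovanillin (3-hydroxy-4-methoxybenzaldehyde)
Product: 3 4-methoxybenzene-1,3-diol, via aryl formate 2 (not isolated)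
Conditions: mCPBA, CH2Cl2, 0 °C to rt; then HCl (cat.), MeOH, rt
Reagents that add atoms: 3-chloroperoxybenzoic acid (mCPBA), O=C(OO)c1cccc(Cl)c1
Why: Baeyer–Villiger (Dakin-type) oxidation, in which the ring, made electron-rich by the para methoxy group, should migrate in preference to hydride to give formate 2, and acid-catalysed methanolysis then frees the diol without exposing the oxidation-prone resorcinol to base and air.

**Step 2**
Reactants: 3 4-methoxybenzene-1,3-diol
Product: 4 1-methoxy-2,4-bis(methoxymethoxy)benzene
Conditions: NaH (2.4 equiv), MOMCl (2.4 equiv), DMF, 0 °C to rt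
Reagents that add atoms: chloromethyl methyl ether (MOMCl), COCCl
Why: Williamson-type O-alkylation of both phenoxides with the reactive α-chloro ether; the methoxymethyl ethers withstand t-BuLi, support the later aryllithium by chelation and come off under mild acid.

**Step 3**
Reactants: 4 1-methoxy-2,4-bis(methoxymethoxy)benzene
Product: 5 1-bromo-5-methoxy-2,4-bis(methoxymethoxy)benzene
Conditions: NBS (1.0 equiv), MeCN, 0 °C to rt, dark
Reagents that add atoms: N-bromosuccinimide (NBS), O=C1CCC(=O)N1Br
Why: Electrophilic aromatic bromination should go to the one position that is para to one acetal oxygen and ortho to the other (the alternatives are the hindered site between the two methoxymethoxy groups and a site meta to both), as in the bromination of 1,2,4-trialkoxybenzenes.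

**Step 4**
Reactants: 6 4-methoxybenzoyl chloride
Product: 7 N,4-dimethoxy-N-methylbenzamide
Conditions: MeNHOMe·HCl, K2CO3, CH2Cl2/H2O, 0 °C to rt
Reagents that add atoms: N,O-dimethylhydroxylamine hydrochloride, CNOC.Cl
Why: Schotten–Baumann acylation of N,O-dimethylhydroxylamine gives the Weinreb amide, the acyl electrophile that stops at the ketone stage in step 5.

**Step 5**
Reactants: 5 1-bromo-5-methoxy-2,4-bis(methoxymethoxy)benzene; 8 2-isocyano-2,4,4-trimethylpentane; 7 N,4-dimethoxy-N-methylbenzamide
Product: 13 1-[5-methoxy-2,4-bis(methoxymethoxy)phenyl]-2-(4-methoxyphenyl)ethane-1,2-dione, via aryllithium 9 (not isolated), via lithium aldimine 10 (not isolated), via lithium alkoxide adduct 11 (not isolated), via imino ketone 12 (not isolated)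
Conditions: t-BuLi (2.0 equiv), THF, −78 °C; then 8 (1.1 equiv), −78 to 0 °C; then 7, −78 °C to rt; then H2O, aq. oxalic acid (1 M), THF, rt
Reagents that add atoms: water, O
Why: Two equivalents of t-BuLi effect bromine–lithium exchange and destroy the t-BuBr formed, so that aryllithium 9, held by the ortho methoxymethoxy oxygen, is the only carbanion present and no alkyl halide is left to alkylate later intermediates; 9 then adds in a 1,1-fashion to the divalent carbon of isocyanide 8 to give lithium aldimine 10 (C6–Cα). Aldimine 10 acts as an aroyl anion equivalent and attacks Weinreb amide 7 to give the chelated tetrahedral adduct 11 (Cα–Cβ), which does not collapse before the quench and so cannot be attacked a second time. Water releases imino ketone 12, and aqueous oxalic acid hydrolyses its hindered ketimine to the 1,2-dione 13 at room temperature, conditions the aryl methoxymethyl ethers should survive. The closest known reaction type is the Walborsky lithium aldimine synthesis (organolithium plus a tertiary-alkyl isocyanide, then an acylating electrophile such as a chloroformate or carbon dioxide) combined with the Weinreb ketone synthesis. No ring closes and no stereocentre is formed, and the dione arrives at its final oxidation level without an oxidation step. The selectivities needed are the site of metalation, fixed by the bromine at the future C6 (direct lithiation would go between the two acetal oxygens), and single insertion, which follows from the anionic, non-electrophilic nature of 10 and the bulk of the tert-octyl group.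

**Step 6**
Reactants: 13 1-[5-methoxy-2,4-bis(methoxymethoxy)phenyl]-2-(4-methoxyphenyl)ethane-1,2-dione
Product: 14 1-(2,4-dihydroxy-5-methoxyphenyl)-2-(4-methoxyphenyl)ethane-1,2-dione
Conditions: aq. HCl (3 M), THF, 50 °C
Reagents that add atoms: none
Why: Acid-catalysed hydrolysis of the two aryl methoxymethyl acetals; the aqueous medium keeps the 1,2-dione from forming ketals and the aryl methyl ethers are untouched.

**Step 7**
Reactants: 14 1-(2,4-dihydroxy-5-methoxyphenyl)-2-(4-methoxyphenyl)ethane-1,2-dione; 15 3-methylbut-2-enal
Product: 17 dielsianone, via oxatriene 16 (not isolated)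
Conditions: 15 (3 equiv), pyridine, 120 °C, sealed tube
Reagents that add atoms: none
Why: Pyridine-mediated chromenylation of an acylresorcinol, in which aldol-type attack of the ring carbon between the two hydroxyls (future C4a, the only free position ortho to the non-chelated hydroxyl), loss of water to oxatriene 16 and oxa-6π electrocyclisation through that oxygen should give the 2,2-dimethyl-2H-chromene while the hydroxyl hydrogen-bonded to the ketone stays free, as in the known annulation of 2,4-dihydroxyacetophenones.

**Compound list**
1 | isovanillin (3-hydroxy-4-methoxybenzaldehyde) | COc1ccc(C=O)cc1O | starting material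
2 | 3-hydroxy-4-methoxyphenyl formate | COc1ccc(OC=O)cc1O | intermediate
3 | 4-methoxybenzene-1,3-diol | COc1ccc(O)cc1O | intermediate
4 | 1-methoxy-2,4-bis(methoxymethoxy)benzene | COCOc1ccc(OC)c(OCOC)c1 | intermediate
5 | 1-bromo-5-methoxy-2,4-bis(methoxymethoxy)benzene | COCOc1cc(OCOC)c(Br)cc1OC | intermediate
6 | 4-methoxybenzoyl chloride | COc1ccc(C(Cl)=O)cc1 | starting material
7 | N,4-dimethoxy-N-methylbenzamide | COc1ccc(C(=O)N(C)OC)cc1 | intermediate
8 | 2-isocyano-2,4,4-trimethylpentane | [C-]#[N+]C(C)(C)CC(C)(C)C | starting material
9 | [5-methoxy-2,4-bis(methoxymethoxy)phenyl]lithium | [Li]c1cc(OC)c(OCOC)cc1OCOC | intermediate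
10 | {[5-methoxy-2,4-bis(methoxymethoxy)phenyl][(2,4,4-trimethylpentan-2-yl)imino]methyl}lithium | [Li]C(=NC(C)(C)CC(C)(C)C)c1cc(OC)c(OCOC)cc1OCOC | intermediate
11 | lithium 2-[5-methoxy-2,4-bis(methoxymethoxy)phenyl]-1-[methoxy(methyl)amino]-1-(4-methoxyphenyl)-2-[(2,4,4-trimethylpentan-2-yl)imino]ethan-1-olate | [Li]OC(N(C)OC)(c1ccc(OC)cc1)C(=NC(C)(C)CC(C)(C)C)c1cc(OC)c(OCOC)cc1OCOC | intermediate
12 | 2-[5-methoxy-2,4-bis(methoxymethoxy)phenyl]-1-(4-methoxyphenyl)-2-[(2,4,4-trimethylpentan-2-yl)imino]ethan-1-one (imine geometry not defined) | COCOc1cc(OCOC)c(C(=NC(C)(C)CC(C)(C)C)C(=O)c2ccc(OC)cc2)cc1OC | intermediate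
13 | 1-[5-methoxy-2,4-bis(methoxymethoxy)phenyl]-2-(4-methoxyphenyl)ethane-1,2-dione | COCOc1cc(OCOC)c(C(=O)C(=O)c2ccc(OC)cc2)cc1OC | intermediate
14 | 1-(2,4-dihydroxy-5-methoxyphenyl)-2-(4-methoxyphenyl)ethane-1,2-dione | COc1ccc(C(=O)C(=O)c2cc(OC)c(O)cc2O)cc1 | intermediate
15 | 3-methylbut-2-enal | CC(C)=CC=O | starting material
16 | 3-hydroxy-6-methoxy-4-[2-(4-methoxyphenyl)-2-oxoacetyl]-2-(3-methylbut-2-en-1-ylidene)cyclohexa-3,5-dien-1-one (exocyclic alkene geometry not defined) | COC1=CC(C(=O)C(=O)c2ccc(OC)cc2)=C(O)C(=CC=C(C)C)C1=O | intermediate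
17 | dielsianone, 1-(5-hydroxy-8-methoxy-2,2-dimethyl-2H-chromen-6-yl)-2-(4-methoxyphenyl)ethane-1,2-dione | COc1ccc(C(=O)C(=O)c2cc(OC)c3c(c2O)C=CC(C)(C)O3)cc1 | target

**Count**
Total steps: 7. Longest linear sequence: 6 steps (steps 1, 2, 3, 5, 6, 7 from isovanillin); step 4 is a one-step side branch.

**Steps most likely to fail**

1. Step 5. The chelated, electron-rich aryllithium may add only slowly to the hindered isocyanide, so that unconsumed aryllithium is acylated directly by the amide. Acylation of the lithium aldimine may also be incomplete, and the acid needed to hydrolyse the hindered ketimine may begin to strip the acetals. The fallback sets out from 5 and gives up the isocyanide union for an alkyne oxidation. Sonogashira coupling of 5 with 1-ethynyl-4-methoxybenzene (PdCl2(PPh3)2, CuI, Et3N, DMF, 80 °C) should give 1-methoxy-5-[(4-methoxyphenyl)ethynyl]-2,4-bis(methoxymethoxy)benzene F1. Buffered permanganate oxidation of the diarylalkyne (KMnO4, NaHCO3, MgSO4, acetone/H2O, rt) should then give the 1,2-dione, and the route is rejoined at 13.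

2. Step 7. At 120 °C in pyridine the enal may self-condense faster than it attacks the deactivated ring, the base may attack the 1,2-dione, and closure through the chelated oxygen may compete. The fallback sets out from 14 and builds the pyran by a Claisen cascade. Selective O-alkylation of the free, non-chelated hydroxyl with 3-chloro-3-methylbut-1-yne (K2CO3, KI, CuI cat., acetone, reflux) should give 1-{2-hydroxy-5-methoxy-4-[(2-methylbut-3-yn-2-yl)oxy]phenyl}-2-(4-methoxyphenyl)ethane-1,2-dione F2. Heating in o-xylene at 140 °C should bring about aromatic Claisen rearrangement to the only free ortho position, giving after enolisation 1-[2,4-dihydroxy-5-methoxy-3-(3-methylbuta-1,2-dien-1-yl)phenyl]-2-(4-methoxyphenyl)ethane-1,2-dione F3. A 1,5-hydrogen shift to oxatriene 16 and oxa-6π closure through the oxygen that carried the propargyl group return the route at 17.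

3. Step 1. The peracid may over-oxidise the unprotected, electron-rich phenol, and hydride migration to the carboxylic acid may compete with aryl migration. The fallback sets out from 1 and masks the phenol before the oxidation. MOMCl and iPr2NEt in CH2Cl2 should give 4-methoxy-3-(methoxymethoxy)benzaldehyde F4. Baeyer–Villiger oxidation (mCPBA, CH2Cl2) should give 4-methoxy-3-(methoxymethoxy)phenyl formate F5, which basic methanolysis (K2CO3, MeOH) should cleave to 4-methoxy-3-(methoxymethoxy)phenol F6. A second methoxymethylation (NaH, MOMCl, DMF) rejoins the route at 4.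

**Further compounds**
F1 | step 5 | 1-methoxy-5-[(4-methoxyphenyl)ethynyl]-2,4-bis(methoxymethoxy)benzene | COCOc1cc(OCOC)c(C#Cc2ccc(OC)cc2)cc1OC
F2 | step 7 | 1-{2-hydroxy-5-methoxy-4-[(2-methylbut-3-yn-2-yl)oxy]phenyl}-2-(4-methoxyphenyl)ethane-1,2-dione | COc1ccc(C(=O)C(=O)c2cc(OC)c(OC(C)(C)C#C)cc2O)cc1
F3 | step 7 | 1-[2,4-dihydroxy-5-methoxy-3-(3-methylbuta-1,2-dien-1-yl)phenyl]-2-(4-methoxyphenyl)ethane-1,2-dione | COc1ccc(C(=O)C(=O)c2cc(OC)c(O)c(C=C=C(C)C)c2O)cc1
F4 | step 1 | 4-methoxy-3-(methoxymethoxy)benzaldehyde | COCOc1cc(C=O)ccc1OC
F5 | step 1 | 4-methoxy-3-(methoxymethoxy)phenyl formate | COCOc1cc(OC=O)ccc1OC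
F6 | step 1 | 4-methoxy-3-(methoxymethoxy)phenol | COCOc1cc(O)ccc1OC
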